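**Assumption:** Altisin (5-hydroxy-7,8,2',6'-tetramethoxyflavone, C19H18O7) has no stereocentre, and the symmetric 2,6-dimethoxyphenyl ring rules out atropisomers. It is achiral, so there is no enantiomer to control and the route targets the structure as drawn.

## Retrosynthetic overview

1. Altisin ⇒ 5,7,8,2',6'-pentamethoxyflavone by chelation-controlled cleavage of the 5-OMe peri to the C4 carbonyl (last step).
2. The pyranone C-ring (the only ring formed) ⇒ 2'-hydroxychalcone by oxidative cyclisation (oxa-Michael, then dehydrogenation).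
3. Chalcone ⇒ 2'-hydroxy-3',4',6'-trimethoxyacetophenone + 2,6-dimethoxybenzaldehyde (Claisen–Schmidt); the B-ring is bought intact.
4. Acetophenone ⇒ 1,2,3,5-tetramethoxybenzene + acetyl chloride (Friedel–Crafts acylation with in-situ ortho-demethylation); the A-ring is bought intact.

## Route

**Step 1**
Reactants: 1, 1,2,3,5-tetramethoxybenzene; 2, acetyl chloride
Product: 3, 1-(2-hydroxy-3,4,6-trimethoxyphenyl)ethan-1-one (2'-hydroxy-3',4',6'-trimethoxyacetophenone)
Conditions: AcCl (1.3 eq), AlCl3 (2.5–3 eq), dry Et2O, 0 °C → rt, 24–48 h; then ice/aq HCl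
Reagents that add atoms: acetyl chloride (2), CC(=O)Cl
Why: Friedel–Crafts acylation can only occur at the two equivalent free positions (C4/C6). The Al-chelated aryl ketone then loses the more crowded ortho-methoxy, the one flanked by the acyl group and another OMe, giving the chelated 2-hydroxy ketone.

**Step 2**
Reactants: 3, 2'-hydroxy-3',4',6'-trimethoxyacetophenone; 4, 2,6-dimethoxybenzaldehyde (1.2 eq)
Product: 5, (E)-3-(2,6-dimethoxyphenyl)-1-(2-hydroxy-3,4,6-trimethoxyphenyl)prop-2-en-1-one (2'-hydroxychalcone)
Conditions: 50% aq KOH (excess), EtOH, rt, 48–72 h; then cold dil. HCl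
Reagents that add atoms: 2,6-dimethoxybenzaldehyde (4), COc1cccc(OC)c1C=O
Why: Claisen–Schmidt aldol condensation of the methyl ketone enolate with a non-enolisable aldehyde, followed by E1cB dehydration to the conjugated E-enone. Any flavanone formed by partial ring closure is equally usable in Step 3.

**Step 3**
Reactants: 5, the 2'-hydroxychalcone
Product: 6, 2-(2,6-dimethoxyphenyl)-5,7,8-trimethoxy-4H-chromen-4-one (5,7,8,2',6'-pentamethoxyflavone)
Conditions: I2 (0.1 eq), DMSO, 130 °C, 2–4 h; aq Na2S2O3 work-up
Reagents that add atoms: none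
Why: I2/DMSO oxidative cyclisation: intramolecular oxa-Michael addition of the only free phenol gives the flavanone, which is α-iodinated and loses HI to give the flavone (DMSO re-oxidises HI to I2). With a single free OH the 5,7,8-pattern is unambiguous.

**Step 4**
Reactants: 6, 5,7,8,2',6'-pentamethoxyflavone
Product: 7, Altisin, 2-(2,6-dimethoxyphenyl)-5-hydroxy-7,8-dimethoxy-4H-chromen-4-one
Conditions: BCl3 (1 M in CH2Cl2, 1.5–2 eq), CH2Cl2, −78 → 0 °C, 1–2 h; then aq HCl/MeOH to break the boron chelate
Reagents that add atoms: none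
Why: Chelation-directed Lewis-acid ether cleavage: boron bridges the C4 carbonyl and the peri 5-OMe, so only that methyl is removed. The 7-, 8-, 2'- and 6'-OMe groups cannot chelate and survive, and the cold, non-protic conditions avoid Wessely–Moser ring-opening isomerisation.

## Compound list

1 | 1,2,3,5-tetramethoxybenzene | COc1cc(OC)c(OC)c(OC)c1 | starting material
2 | acetyl chloride | CC(=O)Cl | starting material
3 | 1-(2-hydroxy-3,4,6-trimethoxyphenyl)ethan-1-one | CC(=O)c1c(O)c(OC)c(OC)cc1OC | intermediate
4 | 2,6-dimethoxybenzaldehyde | COc1cccc(OC)c1C=O | starting material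
5 | (E)-3-(2,6-dimethoxyphenyl)-1-(2-hydroxy-3,4,6-trimethoxyphenyl)prop-2-en-1-one | COc1cccc(OC)c1/C=C/C(=O)c1c(O)c(OC)c(OC)cc1OC | intermediate
6 | 2-(2,6-dimethoxyphenyl)-5,7,8-trimethoxy-4H-chromen-4-one | COc1cccc(OC)c1-c1cc(=O)c2c(OC)cc(OC)c(OC)c2o1 | intermediate
7 | Altisin, 2-(2,6-dimethoxyphenyl)-5-hydroxy-7,8-dimethoxy-4H-chromen-4-one | COc1cccc(OC)c1-c1cc(=O)c2c(O)cc(OC)c(OC)c2o1 | target

## Summary

Total steps: 4. Longest linear sequence: 4 (1 → 3 → 5 → 6 → 7).

Steps most likely to fail:

1. **Step 1 (acylation with site-selective mono-demethylation).** Risks are cleavage of the wrong ortho-OMe, over-demethylation, or isolation of the undemethylated tetramethoxy ketone. Fallback: install the C8 oxygen late instead. Convert 2',4',6'-trihydroxyacetophenone to 5,7-dihydroxy-2',6'-dimethoxyflavone (LiHMDS with 2,6-dimethoxybenzoyl chloride, then H2SO4/AcOH), hydroxylate C8 by Elbs persulfate oxidation (para to 5-OH), and methylate the 7- and 8-OH with Me2SO4/K2CO3. The hydrogen-bonded 5-OH stays free, so this also removes Step 4.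

2. **Step 3 (I2/DMSO cyclisation).** The β-carbon carries a hindered, electron-rich 2,6-dimethoxyphenyl group, so the oxa-Michael step may be slow, and the activated A-ring could be iodinated. Fallback: a Baker–Venkataraman route that skips the chalcone. O-acylate 3 with 2,6-dimethoxybenzoyl chloride (pyridine/DMAP), rearrange to the 1,3-diketone (KOH/pyridine, 50 °C), and cyclodehydrate to 6 (cat. H2SO4, AcOH, 100 °C).

3. **Step 4 (selective 5-O-demethylation).** Risks are additional cleavage at 8-OMe or 2'/6'-OMe, or incomplete reaction. Fallback: carry O-5 as a benzyl ether. Cleave the 6-OMe of 3 with BCl3 to give 2,6-dihydroxy-3,4-dimethoxyacetophenone, mono-benzylate the less hindered 6-OH (BnBr, K2CO3), run Steps 2–3 on that ketone, and finish with hydrogenolysis (H2, Pd/C, EtOAc). The regioselectivity of the mono-benzylation is the weak point of this fallback.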